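**Retrosynthetic overview**
- The strategy rests on the (2′Z,4′E)-3′-methylpenta-2′,4′-dienyl tether between C1 of ring A (the trimethylcyclohexenol) and carbinol C1′ on ring B. C1′, C2′=C3′(CH3), C4′, C5′ and an oxygen on C5′ map onto a six-membered 4-methyl-5,6-dihydropyran-2-one, in which the trisubstituted alkene can only be Z.
- Endgame: the four silyl ethers come off last. The C1′ carbinol comes from ketone 30 by substrate-controlled reduction. The C1′–C1 (ring B) bond comes from Weinreb amide 15 and the lithiated ring B epoxide 28.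
- Amide 15 comes from acid 13, and 13 from E1cB opening of lactone 11. Lactone 11 comes from vinylogous aldol addition and lactonisation of aldehyde 6 with methyl 3-methylbut-2-enoate 7 (bond C4′–C5′).
- Ring A comes from geranyl acetate by Shi epoxidation and cationic cyclisation. Ring B is the benzene ring of 16, taken through para-bromination, Andersen sulfinylation, quinone formation, sulfoxide-directed epoxidation, reduction and double inversion.
- Order of ring formation: ring A carbocycle (step 2), temporary pyranone (closed in step 6, opened in step 7). The ring B carbocycle is carried from 16 and its oxirane closes in step 13.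

Key step: step 6

Conventions: TBS = tert-butyldimethylsilyl, Tol = 4-methylphenyl. Ring B is numbered as 7-oxabicyclo[4.1.0]hept-3-ene (C1 = quaternary oxirane carbon, C6 = oxirane CH). Side-chain atoms are primed.
Assumption: the carbinol centre of 10 and 11 is drawn as the Felkin–Anh epimer; it is destroyed in step 7, so either epimer serves.

Step 1
Reactants: 1 geranyl acetate
Product: 2 (2E)-5-[(2R)-3,3-dimethyloxiran-2-yl]-3-methylpent-2-en-1-yl acetate
Conditions: D-fructose-derived Shi ketone (30 mol %), Oxone, K2CO3, Bu4NHSO4 (cat.), MeCN–DMM/aq. Na2B4O7–EDTA, 0 °C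
Reagents that add atoms: potassium peroxymonosulfate (Oxone) [K+].[O-]S(=O)(=O)OO
Why: Shi asymmetric epoxidation, in which the chiral dioxirane prefers the electron-rich distal trisubstituted alkene over the acetate-deactivated C2=C3 alkene, and the spiro transition state of the D-fructose-derived catalyst should deliver oxygen to the face that gives the R epoxide.

Step 2
Reactants: 2 epoxygeranyl acetate
Product: 3 [(1S,5R)-5-hydroxy-2,6,6-trimethylcyclohex-2-en-1-yl]methyl acetate
Conditions: ZrCl4 (30 mol %), CH2Cl2, −20 °C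
Reagents that add atoms: none
Why: Lewis-acid-promoted cationic epoxide–alkene cyclisation through a chair, in which anti opening at the tertiary oxirane carbon keeps the C–O centre (now C5, R), the E-alkene places the acetoxymethyl group equatorial and cis to the hydroxyl (C1, S), and the tertiary cation should lose the ring proton to give the endocyclic alkene, any exocyclic isomer being removed by chromatography.

Step 3
Reactants: 3 hydroxy acetate
Product: 4 [(1S,5R)-5-(TBSO)-2,6,6-trimethylcyclohex-2-en-1-yl]methyl acetate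
Conditions: TBSOTf, 2,6-lutidine, CH2Cl2, 0 °C
Reagents that add atoms: tert-butyldimethylsilyl triflate CC(C)(C)[Si](C)(C)OS(=O)(=O)C(F)(F)F
Why: Silyl ether formation with the silyl triflate, chosen because the secondary alcohol is neopentyl, touches no stereocentre and leaves the acetate intact.

Step 4
Reactants: 4 silyl ether acetate
Product: 5 [(1S,5R)-5-(TBSO)-2,6,6-trimethylcyclohex-2-en-1-yl]methanol
Conditions: K2CO3 (cat.), MeOH, rt
Reagents that add atoms: none
Why: Base-catalysed transesterification frees the primary alcohol while the hindered TBS ether is stable to carbonate in methanol.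

Step 5
Reactants: 5 primary alcohol
Product: 6 (1S,5R)-5-(TBSO)-2,6,6-trimethylcyclohex-2-ene-1-carbaldehyde
Conditions: Dess–Martin periodinane, pyridine, CH2Cl2, 0 °C
Reagents that add atoms: none
Why: Dess–Martin oxidation runs under buffered conditions free of strong base, so the α-stereocentre and the β,γ-position of the ring alkene should survive, and the aldehyde is used at once.

Step 6
Reactants: 6 ring A aldehyde; 7 methyl 3-methylbut-2-enoate
Product: 11 (6S)-6-[(1S,5R)-5-(TBSO)-2,6,6-trimethylcyclohex-2-en-1-yl]-4-methyl-5,6-dihydro-2H-pyran-2-one, via lithium dienolate 8 (not isolated), via chlorozinc dienolate 9 (not isolated), via zinc alkoxide adduct 10 (not isolated)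
Conditions: 7, LDA, THF, −78 °C; ZnCl2, −78 → −30 °C; then 6, −30 °C → rt; H2O
Reagents that add atoms: none
Why: LDA removes a γ-proton of 7 to give dienolate 8, which is passed on to zinc (9) so that the nucleophile is too weakly basic to enolise or conjugate the β,γ-unsaturated aldehyde 6. Addition at the α-carbon is fast but reversible, whereas attack of the γ-carbon on the formyl carbon forms the C4′–C5′ bond and gives alkoxide 10. This is a vinylogous aldol (vinylogous Reformatsky-type) addition followed by lactonisation, a reaction type long applied to cyclocitral- and ionylidene-type aldehydes. Only the adduct whose new chain stands cis to the ester on C2′=C3′ can reach the carbonyl, and its alkoxide closes the dihydropyranone by 6-exo-trig acyl substitution with loss of methoxide, so the ring fixes the Z geometry and drains the α/γ and E/Z equilibria. The new carbinol centre (C6 of the lactone) is set by Felkin–Anh attack anti to the quaternary C6 of ring A and is expected as S, but it is erased in step 7. The step needs γ- over α-selectivity and retention of C1 and of the C2=C3 alkene of ring A; irreversible ring closure secures the first, and the low basicity of zinc together with the tertiary, neopentyl α-C–H secures the second.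

Step 7
Reactants: 11 lactone
Product: 13 (2Z,4E)-5-[(1S,5R)-5-(TBSO)-2,6,6-trimethylcyclohex-2-en-1-yl]-3-methylpenta-2,4-dienoic acid, via potassium dienoate 12 (not isolated)
Conditions: KOt-Bu, THF, −40 → 0 °C; then 1 M HCl to pH 4
Reagents that add atoms: none
Why: E1cB eliminative opening of a 5,6-dihydropyran-2-one, in which deprotonation at the ring methylene gives a dienolate that expels the carboxylate from C6, the ring-derived C2′=C3′ stays Z, the new C4′=C5′ alkene forms E to avoid strain against bulky ring A, and the carboxylate charge blocks further deprotonation at the doubly allylic C1 of ring A.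

Step 8
Reactants: 13 dienoic acid
Product: 15 (2Z,4E)-5-[(1S,5R)-5-(TBSO)-2,6,6-trimethylcyclohex-2-en-1-yl]-N-methoxy-N,3-dimethylpenta-2,4-dienamide, via acyl imidazolide 14 (not isolated)
Conditions: CDI, CH2Cl2, 0 °C; then MeNH(OMe)·HCl, rt, dark
Reagents that add atoms: N,O-dimethylhydroxylamine hydrochloride CNOC.Cl
Why: Weinreb amide synthesis through the acyl imidazolide proceeds near neutrality without an acid chloride or nucleophilic catalyst, so Z to E leakage of the dienoyl unit should be avoided.

Step 9
Reactants: 16 2,5-dimethoxybenzyl alcohol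
Product: 17 (4-bromo-2,5-dimethoxyphenyl)methanol
Conditions: NBS, MeCN, 0 °C → rt
Reagents that add atoms: N-bromosuccinimide O=C1CCC(=O)N1Br
Why: Electrophilic aromatic bromination goes to C4, which is ortho to a methoxy group, para to the hydroxymethyl group and the least hindered activated position.

Step 10
Reactants: 17 bromo alcohol
Product: 18 [(4-bromo-2,5-dimethoxyphenyl)methoxy](tert-butyl)dimethylsilane
Conditions: TBSCl, imidazole, DMF, rt
Reagents that add atoms: tert-butyldimethylsilyl chloride CC(C)(C)[Si](C)(C)Cl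
Why: Standard silylation of a primary benzylic alcohol removes the acidic proton before metalation.

Step 11
Reactants: 18 aryl bromide; 19 (1R,2S,5R)-menthyl (S)-p-toluenesulfinate
Product: 21 tert-butyl({2,5-dimethoxy-4-[(S)-4-methylbenzenesulfinyl]phenyl}methoxy)dimethylsilane, via aryl Grignard reagent 20 (not isolated)
Conditions: Mg, THF, reflux; then 19, toluene–THF, 0 °C; H2O
Reagents that add atoms: none
Why: Andersen sulfoxide synthesis, in which the aryl Grignard reagent displaces menthoxide with clean inversion at sulfur and so sets the S-configured sulfinyl centre.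

Step 12
Reactants: 21 aryl sulfoxide
Product: 22 2-[(TBSO)methyl]-5-[(S)-4-methylbenzenesulfinyl]cyclohexa-2,5-diene-1,4-dione
Conditions: (NH4)2Ce(NO3)6, MeCN–H2O, 0 °C
Reagents that add atoms: water O
Why: Cerium(IV) oxidative demethylation of a hydroquinone dimethyl ether gives the quinone without touching the sulfoxide, and short contact at 0 °C should spare the primary silyl ether.

Step 13
Reactants: 22 sulfinylquinone
Product: 23 (1R,6S)-4-[(TBSO)methyl]-1-[(S)-4-methylbenzenesulfinyl]-7-oxabicyclo[4.1.0]hept-3-ene-2,5-dione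
Conditions: t-BuOOH (decane), Triton B (cat.), THF, −40 °C
Reagents that add atoms: tert-butyl hydroperoxide CC(C)(C)OO
Why: Weitz–Scheffer nucleophilic epoxidation picks the alkene that is activated by both a carbonyl and the sulfinyl group, and in the non-chelated rotamer with S=O eclipsing that C=C the tolyl group covers one face, so the peroxide should add from the lone-pair face and set C1 and C6 as drawn, the minor diastereomer being separable.

Step 14
Reactants: 23 epoxyquinone
Product: 24 (1S,2R,5S,6S)-4-[(TBSO)methyl]-1-[(S)-4-methylbenzenesulfinyl]-7-oxabicyclo[4.1.0]hept-3-ene-2,5-diol (both hydroxyls cis to the oxirane oxygen)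
Conditions: NaBH4, CeCl3·7H2O, MeOH–CH2Cl2, −78 °C
Reagents that add atoms: none
Why: Luche 1,2-reduction of the flat enedione, in which hydride adds to each carbonyl anti to the adjacent oxirane C–O bond on the open face, so both new carbinols (C2, C5) should form cis to the epoxide oxygen.

Step 15
Reactants: 24 all-cis epoxy diol
Product: 25 (1S,2S,5R,6S)-4-[(TBSO)methyl]-1-[(S)-4-methylbenzenesulfinyl]-7-oxabicyclo[4.1.0]hept-3-ene-2,5-diyl bis(chloroacetate) (both esters trans to the oxirane oxygen)
Conditions: ClCH2CO2H, PPh3, DIAD, toluene, 0 °C → rt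
Reagents that add atoms: chloroacetic acid OC(=O)CCl
Why: Double Mitsunobu inversion with the strongly acidic chloroacetic acid used for hindered alcohols, in which each allylic alkoxyphosphonium ion is displaced by SN2 from the face opposite the epoxide oxygen, the backside of C2 staying open because the sulfinyl group on C1 lies close to the ring plane.

Step 16
Reactants: 25 bis(chloroacetate)
Product: 26 (1S,2S,5R,6S)-4-[(TBSO)methyl]-1-[(S)-4-methylbenzenesulfinyl]-7-oxabicyclo[4.1.0]hept-3-ene-2,5-diol (both hydroxyls trans to the oxirane oxygen)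
Conditions: K2CO3 (cat.), MeOH, −20 °C
Reagents that add atoms: none
Why: Transesterification of the activated chloroacetates is fast at low temperature, so the alkoxide concentration stays too low for Payne-type attack on the sulfinyl oxirane.

Step 17
Reactants: 26 trans,trans epoxy diol
Product: 27 (1R,2S,5R,6S)-2,5-bis(TBSO)-4-[(TBSO)methyl]-1-[(S)-4-methylbenzenesulfinyl]-7-oxabicyclo[4.1.0]hept-3-ene
Conditions: TBSOTf, 2,6-lutidine, CH2Cl2, −78 → 0 °C
Reagents that add atoms: tert-butyldimethylsilyl triflate CC(C)(C)[Si](C)(C)OS(=O)(=O)C(F)(F)F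
Why: Silylation with the triflate covers both secondary alcohols, including the hindered one at C2, and the sulfoxide has no α-hydrogen so no Pummerer pathway is open.

Step 18
Reactants: 27 ring B sulfinyl oxirane; 15 Weinreb amide
Product: 30 (2Z,4E)-1-{(1S,2S,5R,6S)-2,5-bis(TBSO)-4-[(TBSO)methyl]-7-oxabicyclo[4.1.0]hept-3-en-1-yl}-5-[(1S,5R)-5-(TBSO)-2,6,6-trimethylcyclohex-2-en-1-yl]-3-methylpenta-2,4-dien-1-one, via oxiranyllithium 28 (not isolated), via tetrahedral lithium adduct 29 (not isolated)
Conditions: 27, t-BuLi, THF, −100 °C, 2 min; then 15, −100 → −78 °C; AcOH, −78 °C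
Reagents that add atoms: none
Why: Sulfoxide–lithium exchange on a sulfinyl oxirane followed by Weinreb ketone synthesis, in which t-BuLi is used because its sulfoxide by-product has no acidic α-hydrogen, the ring fusion locks the carbanion so C1 is kept with retention, the gauche C–Li/C2–O arrangement and the strain of an allene oxide disfavour β-elimination, and the chelated adduct 29 stops over-addition.

Step 19
Reactants: 30 epoxy dienone
Product: 31 (1S,2Z,4E)-1-{(1S,2S,5R,6S)-2,5-bis(TBSO)-4-[(TBSO)methyl]-7-oxabicyclo[4.1.0]hept-3-en-1-yl}-5-[(1S,5R)-5-(TBSO)-2,6,6-trimethylcyclohex-2-en-1-yl]-3-methylpenta-2,4-dien-1-ol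
Conditions: NaBH4, CeCl3·7H2O, MeOH–THF, −78 → −40 °C
Reagents that add atoms: none
Why: Luche 1,2-reduction of an α,β-epoxy enone, in which the Felkin–Anh rotamer (hydride anti to the oxirane C1–O bond, dienyl group turned away from C2) and the cerium chelate between carbonyl and oxirane oxygens both expose the same face and should give the erythro, 1′S carbinol.

Step 20
Reactants: 31 tetrakis-TBS ether
Product: 32 target, (1R,2S,5R,6S)-1-{(1S,2Z,4E)-1-hydroxy-5-[(1S,5R)-5-hydroxy-2,6,6-trimethylcyclohex-2-en-1-yl]-3-methylpenta-2,4-dien-1-yl}-4-(hydroxymethyl)-7-oxabicyclo[4.1.0]hept-3-ene-2,5-diol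
Conditions: HF·pyridine, pyridine, THF, 0 °C → rt
Reagents that add atoms: none
Why: Fluoride-mediated global desilylation in pyridine-buffered medium removes all four TBS groups without the base that would start Payne migration of the trans epoxy alcohols and without the acidity that would ionise the dienyl carbinol.

**Compound list**

| No. | Name | SMILES | Role |
|---|---|---|---|
| 1 | geranyl acetate | CC(C)=CCC/C(C)=C/COC(C)=O | starting material |
| 2 | (6R)-6,7-epoxygeranyl acetate | CC1(C)O[C@@H]1CC/C(C)=C/COC(C)=O | intermediate |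
| 3 | [(1S,5R)-5-hydroxy-2,6,6-trimethylcyclohex-2-en-1-yl]methyl acetate | CC1=CC[C@@H](O)C(C)(C)[C@H]1COC(C)=O | intermediate |
| 4 | TBS ether of 3 | CC1=CC[C@@H](O[Si](C)(C)C(C)(C)C)C(C)(C)[C@H]1COC(C)=O | intermediate |
| 5 | ring A primary alcohol | CC1=CC[C@@H](O[Si](C)(C)C(C)(C)C)C(C)(C)[C@H]1CO | intermediate |
| 6 | ring A aldehyde | CC1=CC[C@@H](O[Si](C)(C)C(C)(C)C)C(C)(C)[C@H]1C=O | intermediate |
| 7 | methyl 3-methylbut-2-enoate | CC(C)=CC(=O)OC | starting material |
| 8 | lithium dienolate of 7 | C=C(C)C=C(OC)[O-].[Li+] | intermediate |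
| 9 | chlorozinc dienolate of 7 | C=C(C)C=C(OC)O[Zn]Cl | intermediate |
| 10 | chlorozinc alkoxide of the (Z)-γ-adduct | CC1=CC[C@@H](O[Si](C)(C)C(C)(C)C)C(C)(C)[C@H]1[C@@H](O[Zn]Cl)C/C(C)=C\C(=O)OC | intermediate |
| 11 | 6-(ring A)-4-methyl-5,6-dihydropyran-2-one | CC1=CC[C@@H](O[Si](C)(C)C(C)(C)C)C(C)(C)[C@H]1[C@@H]2CC(C)=CC(=O)O2 | intermediate |
| 12 | potassium (2Z,4E)-dienoate | CC1=CC[C@@H](O[Si](C)(C)C(C)(C)C)C(C)(C)[C@H]1/C=C/C(C)=C\C(=O)[O-].[K+] | intermediate |
| 13 | (2Z,4E)-dienoic acid | CC1=CC[C@@H](O[Si](C)(C)C(C)(C)C)C(C)(C)[C@H]1/C=C/C(C)=C\C(=O)O | intermediate |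
| 14 | (2Z,4E)-dienoyl imidazolide | CC1=CC[C@@H](O[Si](C)(C)C(C)(C)C)C(C)(C)[C@H]1/C=C/C(C)=C\C(=O)n1ccnc1 | intermediate |
| 15 | (2Z,4E)-Weinreb amide | CC1=CC[C@@H](O[Si](C)(C)C(C)(C)C)C(C)(C)[C@H]1/C=C/C(C)=C\C(=O)N(C)OC | intermediate |
| 16 | 2,5-dimethoxybenzyl alcohol | COc1ccc(OC)c(CO)c1 | starting material |
| 17 | (4-bromo-2,5-dimethoxyphenyl)methanol | COc1cc(Br)c(OC)cc1CO | intermediate |
| 18 | TBS ether of 17 | COc1cc(Br)c(OC)cc1CO[Si](C)(C)C(C)(C)C | intermediate |
| 19 | (1R,2S,5R)-menthyl (S)-p-toluenesulfinate | CC(C)[C@@H]1CC[C@@H](C)C[C@H]1O[S@](=O)c1ccc(C)cc1 | starting material |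
| 20 | aryl Grignard reagent from 18 | COc1cc([Mg]Br)c(OC)cc1CO[Si](C)(C)C(C)(C)C | intermediate |
| 21 | (S)-aryl p-tolyl sulfoxide | COc1cc([S@@](=O)c2ccc(C)cc2)c(OC)cc1CO[Si](C)(C)C(C)(C)C | intermediate |
| 22 | (S)-sulfinylquinone | O=C1C=C(CO[Si](C)(C)C(C)(C)C)C(=O)C=C1[S@@](=O)c1ccc(C)cc1 | intermediate |
| 23 | sulfinyl epoxyquinone | Cc1ccc(cc1)[S@](=O)[C@]12O[C@H]1C(=O)C(CO[Si](C)(C)C(C)(C)C)=CC2=O | intermediate |
| 24 | epoxy diol, hydroxyls cis to oxirane O | Cc1ccc(cc1)[S@](=O)[C@]12O[C@H]1[C@@H](O)C(CO[Si](C)(C)C(C)(C)C)=C[C@H]2O | intermediate |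
| 25 | bis(chloroacetate), esters trans to oxirane O | Cc1ccc(cc1)[S@](=O)[C@]12O[C@H]1[C@H](OC(=O)CCl)C(CO[Si](C)(C)C(C)(C)C)=C[C@@H]2OC(=O)CCl | intermediate |
| 26 | epoxy diol, hydroxyls trans to oxirane O | Cc1ccc(cc1)[S@](=O)[C@]12O[C@H]1[C@H](O)C(CO[Si](C)(C)C(C)(C)C)=C[C@@H]2O | intermediate |
| 27 | tris-TBS sulfinyl oxirane | Cc1ccc(cc1)[S@](=O)[C@]12O[C@H]1[C@H](O[Si](C)(C)C(C)(C)C)C(CO[Si](C)(C)C(C)(C)C)=C[C@@H]2O[Si](C)(C)C(C)(C)C | intermediate |
| 28 | ring B oxiranyllithium | [Li][C@]12O[C@H]1[C@H](O[Si](C)(C)C(C)(C)C)C(CO[Si](C)(C)C(C)(C)C)=C[C@@H]2O[Si](C)(C)C(C)(C)C | intermediate |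
| 29 | tetrahedral lithium adduct of 28 and 15 | CC1=CC[C@@H](O[Si](C)(C)C(C)(C)C)C(C)(C)[C@H]1/C=C/C(C)=C\C([O-])(N(C)OC)[C@]12O[C@H]1[C@H](O[Si](C)(C)C(C)(C)C)C(CO[Si](C)(C)C(C)(C)C)=C[C@@H]2O[Si](C)(C)C(C)(C)C.[Li+] | intermediate |
| 30 | epoxy dienone | CC1=CC[C@@H](O[Si](C)(C)C(C)(C)C)C(C)(C)[C@H]1/C=C/C(C)=C\C(=O)[C@]12O[C@H]1[C@H](O[Si](C)(C)C(C)(C)C)C(CO[Si](C)(C)C(C)(C)C)=C[C@@H]2O[Si](C)(C)C(C)(C)C | intermediate |
| 31 | (1′S)-carbinol, tetrakis-TBS ether | CC1=CC[C@@H](O[Si](C)(C)C(C)(C)C)C(C)(C)[C@H]1/C=C/C(C)=C\[C@H](O)[C@]12O[C@H]1[C@H](O[Si](C)(C)C(C)(C)C)C(CO[Si](C)(C)C(C)(C)C)=C[C@@H]2O[Si](C)(C)C(C)(C)C | intermediate |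
| 32 | CNP0389279.1 | CC1=CC[C@@H](O)C(C)(C)[C@H]1/C=C/C(C)=C\[C@H](O)[C@]12O[C@H]1[C@H](O)C(CO)=C[C@@H]2O | target |

**Step count**
- Total step count: 20.
- Longest linear sequence: 12 steps (16 → 27 in steps 9–17, then steps 18–20). The ring A line needs 11 steps (steps 1–8, then 18–20).

**Steps most likely to fail**

Step 18. The lithiated epoxide may decay by α-elimination or by loss of the neighbouring silyloxy group. It may also act as a base before it acylates at the hindered carbonyl of the Z-configured amide. The fallback raises the electrophilicity of the partner and reaches the ketone by a redox detour. It sets out from 13 and 27. LiAlH4 (Et2O, 0 °C) reduces 13 to the (2Z,4E)-dienol F1. TEMPO/PhI(OAc)2 oxidises this without loss of the Z geometry to the (2Z,4E)-dienal F2. Anion 28, generated from 27 as before, is captured by the aldehyde at −100 °C to give the C1′-epimeric carbinols F3. Dess–Martin oxidation of the mixture comes back to the route at 30.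

Step 15. Activation may stall at the more hindered C2 hydroxyl, or the carboxylate may enter with allylic shift instead of direct inversion. The fallback separates activation from displacement. It sets out from 24. ClCH2SO2Cl/pyridine gives the bis(chloromethanesulfonate) F4. Caesium acetate with 18-crown-6 in toluene displaces both sulfonates by SN2 to give the trans,trans diacetate F5. Catalytic K2CO3 in methanol at low temperature comes back to the route at 26.

Step 6. The reversible α-adduct may persist, or proton transfer from 6 to the dienolate may cause epimerisation at C1 or migration of the ring alkene into conjugation. The fallback generates the zinc dienolate without any amide base. It sets out from 7 and 6. Wohl–Ziegler bromination of 7 (NBS, AIBN) gives methyl 4-bromo-3-methylbut-2-enoate F6. Zinc insertion in warm THF in the presence of 6 (vinylogous Reformatsky reaction) forms the bromozinc dienolate F7. This adds through its γ-carbon and lactonises, coming back to the route at 11.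

**Further compounds**
F1 | step 18 | (2Z,4E)-5-[(1S,5R)-5-(TBSO)-2,6,6-trimethylcyclohex-2-en-1-yl]-3-methylpenta-2,4-dien-1-ol | CC1=CC[C@@H](O[Si](C)(C)C(C)(C)C)C(C)(C)[C@H]1/C=C/C(C)=C\CO
F2 | step 18 | (2Z,4E)-5-[(1S,5R)-5-(TBSO)-2,6,6-trimethylcyclohex-2-en-1-yl]-3-methylpenta-2,4-dienal | CC1=CC[C@@H](O[Si](C)(C)C(C)(C)C)C(C)(C)[C@H]1/C=C/C(C)=C\C=O
F3 | step 18 | C1′-epimeric carbinols (31 and its 1′R epimer) | CC1=CC[C@@H](O[Si](C)(C)C(C)(C)C)C(C)(C)[C@H]1/C=C/C(C)=C\C(O)[C@]12O[C@H]1[C@H](O[Si](C)(C)C(C)(C)C)C(CO[Si](C)(C)C(C)(C)C)=C[C@@H]2O[Si](C)(C)C(C)(C)C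
F4 | step 15 | bis(chloromethanesulfonate) of 24 | Cc1ccc(cc1)[S@](=O)[C@]12O[C@H]1[C@@H](OS(=O)(=O)CCl)C(CO[Si](C)(C)C(C)(C)C)=C[C@H]2OS(=O)(=O)CCl
F5 | step 15 | diacetate of 26 | Cc1ccc(cc1)[S@](=O)[C@]12O[C@H]1[C@H](OC(C)=O)C(CO[Si](C)(C)C(C)(C)C)=C[C@@H]2OC(C)=O
F6 | step 6 | methyl 4-bromo-3-methylbut-2-enoate | COC(=O)C=C(C)CBr
F7 | step 6 | bromozinc dienolate | C=C(C)C=C(OC)O[Zn]Br
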